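The isoflavone is disconnected at the congested C3–C1' bond between ring C and ring B. Ring B carries methoxy groups at C2', C4' and C6', ortho and para to C1', which make it an exceptional migrating group. A fully O-benzylated chalcone, assembled by Claisen–Schmidt condensation of 2,4,6-tris(benzyloxy)acetophenone with 3-(benzyloxy)-2,4,6-trimethoxybenzaldehyde, is oxidised with Tl(NO3)3 (trivalent thallium) in methanol and trimethyl orthoformate. In one operation ring B shifts from the β- to the α-carbon, which forms the C3–C1' bond intramolecularly and leaves the future C2 as a dimethyl acetal. Hydrogenolysis of the four benzyl ethers and acid-mediated closure of ring C should then deliver the isoflavone.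

Key step: step 6

Remark on the chemistry: the planned structures are consistent with the target (ring B: C2', C4', C6' methoxy, C3' hydroxy; ring A: 5,7-dihydroxy). Ring A is kept fully benzylated so that flavanone or aurone formation cannot intervene before ring C is closed deliberately. The stereocentre at C2 of the rearranged propanone is formed racemic and is erased on aromatisation. 1-[2,4-Bis(benzyloxy)-6-hydroxyphenyl]ethan-1-one (8) is assumed to be a purchasable building block, so ring A needs only one further O-benzylation.

Step 1
Reactants: 1 2,4,6-trimethoxybenzaldehyde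
Product: 3 2,4,6-trimethoxyphenol, via 2,4,6-trimethoxyphenyl formate 2 (not isolated)
Conditions: 30% aq. H2O2 (1.3 equiv), cat. H2SO4, MeOH, rt
Reagents that add atoms: hydrogen peroxide, OO
Why: Acid-catalysed Dakin (Baeyer–Villiger-type) oxidation, in which the electron-rich trimethoxyphenyl group migrates from carbon to peroxide oxygen and formate 2 is methanolysed in the same flask to the phenol, which is air-sensitive and should be carried on at once.

Step 2
Reactants: 3 2,4,6-trimethoxyphenol; 4 benzyl bromide
Product: 5 2-(benzyloxy)-1,3,5-trimethoxybenzene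
Conditions: BnBr (1.1 equiv), K2CO3, DMF, rt, N2
Reagents that add atoms: none
Why: Williamson ether synthesis on a single, unhindered phenoxide with a reactive benzylic bromide; the inert atmosphere protects the oxidation-prone phenol until it is capped.

Step 3
Reactants: 5 2-(benzyloxy)-1,3,5-trimethoxybenzene
Product: 7 3-(benzyloxy)-2,4,6-trimethoxybenzaldehyde, via iminium salt 6 (not isolated)
Conditions: POCl3 (1.5 equiv), DMF, 0 °C to rt; then ice-water
Reagents that add atoms: N,N-dimethylformamide, CN(C)C=O; water, O
Why: Vilsmeier–Haack formylation: the chloroiminium ion attacks the only type of free ring position (C4 and C6 are equivalent), which is ortho to two methoxy groups and para to the third, and hydrolysis of iminium salt 6 releases the aldehyde with the benzyloxy group meta to it.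

Step 4
Reactants: 8 1-[2,4-bis(benzyloxy)-6-hydroxyphenyl]ethan-1-one; 4 benzyl bromide
Product: 9 1-[2,4,6-tris(benzyloxy)phenyl]ethan-1-one
Conditions: BnBr (1.3 equiv), K2CO3 (2.5 equiv), DMF, 70 °C
Reagents that add atoms: none
Why: Williamson ether synthesis on the single remaining phenol: warm carbonate in a dipolar aprotic solvent overcomes its hydrogen bond to the acetyl carbonyl, and with two of the three ring oxygens already capped, C-benzylation of the ring should be minor.

Step 5
Reactants: 9 1-[2,4,6-tris(benzyloxy)phenyl]ethan-1-one; 7 3-(benzyloxy)-2,4,6-trimethoxybenzaldehyde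
Product: 11 (E)-1-[2,4,6-tris(benzyloxy)phenyl]-3-[3-(benzyloxy)-2,4,6-trimethoxyphenyl]prop-2-en-1-one, via aldol adduct 10 (not isolated)
Conditions: KOH (50% aq.), EtOH–THF, rt to 40 °C
Reagents that add atoms: none
Why: Claisen–Schmidt condensation, in which the methyl ketone is the only enolisable partner and the aldehyde has no α-hydrogen, so crossed aldol addition to 10 is followed by E1cB loss of water to the thermodynamically preferred (E)-enone, while benzyl and methyl ethers are inert to hydroxide.

Step 6
Reactants: 11 (E)-1-[2,4,6-tris(benzyloxy)phenyl]-3-[3-(benzyloxy)-2,4,6-trimethoxyphenyl]prop-2-en-1-one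
Product: 13 1-[2,4,6-tris(benzyloxy)phenyl]-2-[3-(benzyloxy)-2,4,6-trimethoxyphenyl]-3,3-dimethoxypropan-1-one (racemic), via oxythallation adduct 12 (not isolated)
Conditions: Tl(NO3)3·3H2O (1.1 equiv), MeOH–HC(OMe)3 (CH2Cl2 co-solvent), 0 °C to rt
Reagents that add atoms: methanol, CO
Why: Trivalent thallium adds electrophilically to the α-carbon of the enone while methanol attacks the β-carbon, giving adduct 12; heterolysis of the weak C–Tl bond with loss of TlNO3 is assisted by ring B, which shifts from the β- to the α-carbon through a phenonium ion and so forms the C3–C1' bond, and the oxocarbenium ion left at the β-carbon is captured by methanol as the dimethyl acetal. The closest known reaction type is the Tl(NO3)3-mediated oxidative rearrangement of O-protected chalcones to 1,2-diaryl-3,3-dimethoxypropan-1-ones used in isoflavone synthesis. No ring is closed, so no mode of closure applies. The new stereocentre at C2 is formed racemic with no controlling element and needs none, since it becomes sp2 when ring C aromatises. The step needs aryl migration in preference to aroyl migration and attack on the enone in preference to oxidation of the alkoxylated rings; the methoxy groups at C2', C4' and C6' make ring B by far the better migrating group, the carbonyl flanked by two benzyloxy groups resists ketalisation (the entry to aroyl-shift ester by-products), and full O-protection with about one equivalent of oxidant suppresses aurone, flavanone and quinone pathways. Tl(NO3)3 is preferred over a trivalent iodine reagent because the free C5'–H of ring B and C3/C5–H of ring A would be prone to aryl–iodonium formation.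

Step 7
Reactants: 13 1-[2,4,6-tris(benzyloxy)phenyl]-2-[3-(benzyloxy)-2,4,6-trimethoxyphenyl]-3,3-dimethoxypropan-1-one
Product: 16 5,7-dihydroxy-3-(3-hydroxy-2,4,6-trimethoxyphenyl)-4H-chromen-4-one, via tetraphenol acetal 14 (not isolated), via 2-methoxyisoflavanone 15 (not isolated)
Conditions: H2 (1 atm), 10% Pd/C, THF–MeOH, rt; filter; then conc. HCl (cat.), MeOH, 60 °C
Reagents that add atoms: none
Why: Catalytic hydrogenolysis cleaves the four benzylic C–O bonds while methyl ethers, acetal and the electron-rich aryl ketone remain, and acid then ionises the acetal of 14 so that either equivalent ortho hydroxyl of ring A closes ring C to 15, which loses methanol to aromatise the pyranone; hydrogenolysis before ring closure keeps the C2=C3 double bond away from H2 and Pd/C.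

Compound list
1 | 2,4,6-trimethoxybenzaldehyde | COc1cc(OC)c(C=O)c(OC)c1 | starting material
2 | 2,4,6-trimethoxyphenyl formate | COc1cc(OC)c(OC=O)c(OC)c1 | intermediate (not isolated)
3 | 2,4,6-trimethoxyphenol | COc1cc(OC)c(O)c(OC)c1 | intermediate
4 | benzyl bromide | BrCc1ccccc1 | starting material
5 | 2-(benzyloxy)-1,3,5-trimethoxybenzene | COc1cc(OC)c(OCc2ccccc2)c(OC)c1 | intermediate
6 | N-{[3-(benzyloxy)-2,4,6-trimethoxyphenyl]methylidene}-N-methylmethanaminium dichlorophosphate | C[N+](C)=Cc1c(OC)cc(OC)c(OCc2ccccc2)c1OC.[O-]P(=O)(Cl)Cl | intermediate (not isolated)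
7 | 3-(benzyloxy)-2,4,6-trimethoxybenzaldehyde | COc1cc(OC)c(C=O)c(OC)c1OCc1ccccc1 | intermediate
8 | 1-[2,4-bis(benzyloxy)-6-hydroxyphenyl]ethan-1-one | CC(=O)c1c(O)cc(OCc2ccccc2)cc1OCc1ccccc1 | starting material
9 | 1-[2,4,6-tris(benzyloxy)phenyl]ethan-1-one | CC(=O)c1c(OCc2ccccc2)cc(OCc2ccccc2)cc1OCc1ccccc1 | intermediate
10 | 1-[2,4,6-tris(benzyloxy)phenyl]-3-[3-(benzyloxy)-2,4,6-trimethoxyphenyl]-3-hydroxypropan-1-one (racemic) | O=C(CC(O)c1c(OC)cc(OC)c(OCc2ccccc2)c1OC)c1c(OCc2ccccc2)cc(OCc2ccccc2)cc1OCc1ccccc1 | intermediate (not isolated)
11 | (E)-1-[2,4,6-tris(benzyloxy)phenyl]-3-[3-(benzyloxy)-2,4,6-trimethoxyphenyl]prop-2-en-1-one | O=C(/C=C/c1c(OC)cc(OC)c(OCc2ccccc2)c1OC)c1c(OCc2ccccc2)cc(OCc2ccccc2)cc1OCc1ccccc1 | intermediate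
12 | 1-[2,4,6-tris(benzyloxy)phenyl]-3-[3-(benzyloxy)-2,4,6-trimethoxyphenyl]-3-methoxy-2-(dinitratothallio)propan-1-one (racemic, relative configuration not defined) | COC(c1c(OC)cc(OC)c(OCc2ccccc2)c1OC)C([Tl](O[N+](=O)[O-])O[N+](=O)[O-])C(=O)c1c(OCc2ccccc2)cc(OCc2ccccc2)cc1OCc1ccccc1 | intermediate (not isolated)
13 | 1-[2,4,6-tris(benzyloxy)phenyl]-2-[3-(benzyloxy)-2,4,6-trimethoxyphenyl]-3,3-dimethoxypropan-1-one (racemic) | COC(OC)C(c1c(OC)cc(OC)c(OCc2ccccc2)c1OC)C(=O)c1c(OCc2ccccc2)cc(OCc2ccccc2)cc1OCc1ccccc1 | intermediate
14 | 2-(3-hydroxy-2,4,6-trimethoxyphenyl)-3,3-dimethoxy-1-(2,4,6-trihydroxyphenyl)propan-1-one (racemic) | COC(OC)C(c1c(OC)cc(OC)c(O)c1OC)C(=O)c1c(O)cc(O)cc1O | intermediate (not isolated)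
15 | 5,7-dihydroxy-3-(3-hydroxy-2,4,6-trimethoxyphenyl)-2-methoxy-2,3-dihydro-4H-chromen-4-one (racemic mixture of diastereomers) | COC1Oc2cc(O)cc(O)c2C(=O)C1c1c(OC)cc(OC)c(O)c1OC | intermediate (not isolated)
16 | 5,7-dihydroxy-3-(3-hydroxy-2,4,6-trimethoxyphenyl)-4H-chromen-4-one | COc1cc(OC)c(-c2coc3cc(O)cc(O)c3c2=O)c(OC)c1O | target

Total steps: 7. Longest linear sequence: 6 steps (steps 1, 2, 3, 5, 6 and 7, from 1 to 16); step 4 supplies ketone 9 for the convergent step 5.

Steps most likely to fail

Step 6. The oxidant may be diverted into oxidation or nitration of the alkoxylated rings A and B, or oxythallation may stall on the hindered, poorly soluble enone so that aryl migration is never reached. Thallium salts are also acutely toxic and need contained handling. The fallback sets out from 11 and returns to the route at 16. Nucleophilic epoxidation of 11 (30% H2O2, aq. NaOH, MeOH–THF, rt) should give the racemic trans-epoxide [3-(3-(benzyloxy)-2,4,6-trimethoxyphenyl)oxiran-2-yl][2,4,6-tris(benzyloxy)phenyl]methanone F1. BF3·OEt2 in CH2Cl2 at 0 °C should open it at the benzylic carbon next to ring B and induce the known 1,2-aroyl shift to the β-keto aldehyde 3-[2,4,6-tris(benzyloxy)phenyl]-2-[3-(benzyloxy)-2,4,6-trimethoxyphenyl]-3-oxopropanal F2, in which ring B already sits on the future C3. Hydrogenolysis (H2, 10% Pd/C, THF–MeOH) should then give, by spontaneous hemiacetal closure, 2,5,7-trihydroxy-3-(3-hydroxy-2,4,6-trimethoxyphenyl)-2,3-dihydro-4H-chromen-4-one F3, which should lose water on brief warming with HCl in MeOH to give 16.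

Step 5. The reversible aldol addition between a doubly ortho-substituted, donor-deactivated aldehyde and a doubly ortho-substituted ketone may be too slow, so that retro-aldol or Cannizzaro consumption of the aldehyde competes. The fallback sets out from 9 and 7 and returns at 11. Bond formation and dehydration are separated: the lithium enolate of 9 is preformed (LiN(SiMe3)2, THF, −78 °C) and added irreversibly to 7, and the aldol 10 is isolated after a cold quench. It is then dehydrated under mild acid (cat. TsOH, toluene, rt to 50 °C) through the benzylic cation stabilised by ring B, giving 11. This makes no compound outside the list (entry F0).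

Step 7. Reduction may run past benzyl ether cleavage: trace acid on the catalyst can close ring C early, after which the C2=C3 double bond or the aryl ketone may be hydrogenated, and the electron-rich tetraphenol may oxidise in air during filtration. The fallback sets out from 13 and returns at 16. The benzyl ethers are cleaved without hydrogen by BCl3 (8 equiv) with pentamethylbenzene as cation scavenger in CH2Cl2 at −78 °C. These conditions should leave the aryl methyl ethers of ring B intact, since none is ortho to a carbonyl group. The same Lewis acid ionises the acetal, and a methanol quench followed by brief warming with cat. HCl in MeOH should complete ring closure through 14 and 15 to 16. This makes no compound outside the list (entry F0).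

Further compounds
F1 | step 6 | [3-(3-(benzyloxy)-2,4,6-trimethoxyphenyl)oxiran-2-yl][2,4,6-tris(benzyloxy)phenyl]methanone (racemic, trans) | O=C([C@@H]1O[C@H]1c1c(OC)cc(OC)c(OCc2ccccc2)c1OC)c1c(OCc2ccccc2)cc(OCc2ccccc2)cc1OCc1ccccc1
F2 | step 6 | 3-[2,4,6-tris(benzyloxy)phenyl]-2-[3-(benzyloxy)-2,4,6-trimethoxyphenyl]-3-oxopropanal (racemic) | O=CC(c1c(OC)cc(OC)c(OCc2ccccc2)c1OC)C(=O)c1c(OCc2ccccc2)cc(OCc2ccccc2)cc1OCc1ccccc1
F3 | step 6 | 2,5,7-trihydroxy-3-(3-hydroxy-2,4,6-trimethoxyphenyl)-2,3-dihydro-4H-chromen-4-one (racemic mixture of diastereomers) | OC1Oc2cc(O)cc(O)c2C(=O)C1c1c(OC)cc(OC)c(O)c1OC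
F0 | step 5 | none | none
F0 | step 7 | none | none
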